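**Time allowed.** Time was what I looked at first, since green stops at 20 min and ochre at 6.0 min, on different charges of starting material but equal charges of reagent, free catalyst and impurity.

in all of them: reagent 1.99 M; free catalyst 95 mM; impurity 140 mM
- beta: starting material 0.37 M; run made earlier
- alpha: starting material 1.5 M; run made earlier
- green: starting material 1.9 M; time 20 min
- ochre: starting material 0.50 M; time 6.0 min

| run | time / min | product / % | starting material / % |
|---|---|---|---|
| beta | 1.33 | 15.2 | 74.9 |
| beta | 4.00 | 34.5 | 61.2 |
| beta | 6.00 | 40.0 | 57.8 |
| beta | 10.0 | 43.9 | 55.3 |
| beta | 15.0 | 46.0 | 54.0 |
| alpha | 3.00 | 13.5 | 82.0 |
| alpha | 6.00 | 23.2 | 74.2 |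
| alpha | 8.00 | 27.7 | 69.6 |
| alpha | 12.0 | 35.7 | 64.2 |
| alpha | 15.0 | 38.0 | 61.8 |

(each reading ± 0.5 percentage points)

- released group is meant together with its idle complex
- the earlier runs were read with a standard deviation of 0.5 percentage points
- candidate steps: starting material + free catalyst -> catalyst intermediate A; reagent + catalyst intermediate A -> catalyst intermediate B; catalyst intermediate B -> released group + catalyst intermediate C; catalyst intermediate C <-> free catalyst + product; free catalyst + released group <-> idle complex; free catalyst + impurity -> spent catalyst

- the flask that ends with the higher amount of product, in percent of the starting material charged, or "neither" when 2 percentage points or less lies between them (green / ochre / neither)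
- final product, as a percentage of the starting material charged, in green
- final product, as a percentage of the starting material charged, in ochre

**Lasting catalyst.** One extreme version of these flasks keeps its catalyst working: alpha's opening pace, in percent of its own charge, held over green's time gave 90.0 %, and beta's opening pace, reckoned the same way, held over ochre's time gave 68.6 %. But beta flattened near 46.0 % at 15.0 min, with 54.0 % of its starting material unused, so I dropped this version.

**Dying catalyst.** The other extreme is a flask left until its catalyst has become spent catalyst. The impurity charge is larger than the catalyst charge, and each catalyst takes one impurity, so in this version 32.1 % of the impurity stays. I let starting material and impurity compete for free catalyst, each at first order, so the fraction of starting material left equals the fraction of impurity left raised to a power, which beta's last reading, taken as beta's end, put at 0.543: this is the selectivity factor, capture by starting material over capture by impurity at equal amounts. Carried back, it gave an end value of 46.0 %, which is beta's last reading again, and since the starting material charge stands nowhere in that reckoning, I took the same end value for green and ochre.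

**Between them.** Beta read 40.0 % at 6.00 min and alpha 38.0 % at 15.0 min, both below that end value, so I expected ochre and green to stop short of it, near these readings; my reckoning gave the end value and no closer figure. The forecast said 39 % for green, 37.5 % for ochre and neither, holding that “The stated times therefore decide the outcome”.

**The flask.** Green gave 38.0 % and ochre 37.7 %, so the answer was neither.

    starting material + free catalyst → catalyst intermediate A (k = 27.0 M⁻¹ min⁻¹)
    reagent + catalyst intermediate A → catalyst intermediate B (k = 1.40 M⁻¹ min⁻¹)
    catalyst intermediate B → released group + catalyst intermediate C (k = 12.0 min⁻¹)
    catalyst intermediate C ⇌ free catalyst + product (K = 4.10 M, k = 2.60 min⁻¹)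
    free catalyst + released group ⇌ idle complex, settled at all times (K = 0.280 M⁻¹)
    free catalyst + impurity → spent catalyst (k = 50.0 M⁻¹ min⁻¹)

At 6.00 min in ochre, free catalyst went to starting material at 3.0 times its rate to impurity, and the selectivity factor times the amount of starting material over the amount of impurity left gave 2.98. Raised to the selectivity factor, the 39 % of impurity left in ochre gave 60.0 % of starting material where ochre held 60 %, and the 47 % of impurity left in the neighbour flask with 0.85 M of starting material, otherwise ochre, gave 66.4 % where that flask held 66 %.

The data come from a simulation with constants of no real substance, and the scatter is random.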